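**Retrosynthetic overview**

1. The target is the umbelliferone ether of a cis-fused 3-oxodrim-7-ene (drimane numbering: decalin C1–C10, C11 = OCH2; H-5, CH3-10 and H-9 on one face). Ring B is a cyclohexene with its C7=C8 bond opposite the ring fusion, so C5–C6 and C9–C10 are the two σ-bonds of a Diels–Alder retron. The partners are the (E)-diene C6=C7–C8(CH3)=C9–C11H2–O-coumarin and the C5=C10 double bond of ring A.
2. The cis H-5/CH3-10 relation is the ring (Z) geometry of the dienophile, and C11 trans to CH3-10 is the endo adduct of the (E)-diene. The cycloaddition therefore joins two halves of similar size at quaternary C10 and sets all three stereocentres.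
3. Ring A enters as a 2,5-cyclohexadienone. Its C1 carbonyl activates C5=C10; its C2=C3 bond is blocked by a phenylthio group on C3 (vinylogous thioester, the latent C3 ketone). After the union, reduction and hydrolysis move the oxygen from C1 to C3, and conjugate reduction of the Δ1-enone ends the route.
4. Ring order: the coumarin (purchased) and ring A (three steps from 2,4,4-trimethylcyclohexenone) come first; ring B is formed last, in the convergent step.

Key step: step 6

Remark: the SMILES is read as (5S,9R,10S) in drimane numbering, i.e. a cis-fused decalin; compounds 1 and 7 are taken as purchasable (1 is otherwise one step from isobutyraldehyde and ethyl vinyl ketone).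

**Route**

Step 1
Reactants: 1 2,4,4-trimethylcyclohex-2-en-1-one
Product: 2 2,4,4-trimethylcyclohexa-2,5-dien-1-one
Conditions: DDQ (1.5 equiv), 1,4-dioxane, reflux
Reagents that add atoms: none
Why: DDQ dehydrogenation of the enone through its cross-conjugated dienol (the only one possible, since C4 is quaternary) gives the 2,5-dienone, the standard preparation of 4,4-dialkylcyclohexa-2,5-dienones.

Step 2
Reactants: 2 2,4,4-trimethylcyclohexa-2,5-dien-1-one
Product: 3 rac-2,4,4-trimethyl-5-(phenylsulfanyl)cyclohex-2-en-1-one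
Conditions: PhSH (1.05 equiv), Et3N (0.1 equiv), CH2Cl2, 0 °C to rt
Reagents that add atoms: thiophenol, Sc1ccccc1
Why: Base-catalysed, reversible thia-Michael addition selects the α-unsubstituted enone (attack at C5), because the adduct of the α-methyl enone is more hindered; the new stereocentre is racemic and is removed in step 3.

Step 3
Reactants: 3 rac-2,4,4-trimethyl-5-(phenylsulfanyl)cyclohex-2-en-1-one
Product: 5 4,4,6-trimethyl-3-(phenylsulfanyl)cyclohexa-2,5-dien-1-one, via α-chloro sulfide 4 (not isolated)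
Conditions: NCS (1.05 equiv), CH2Cl2, 0 °C to rt
Reagents that add atoms: none
Why: NCS chlorinates the sulfide at its only α-C–H (Pummerer-type α-chlorination) and the chloro sulfide loses HCl towards the acidic C6–H, the known oxidation of β-arylthio ketones to β-arylthio enones, giving the vinylogous thioester that blocks C2=C3 and stores the C3 oxygen function.

Step 4
Reactants: 6 umbelliferone (7-hydroxy-2H-chromen-2-one); 7 (2E)-3-methylpent-2-en-4-yn-1-ol
Product: 8 7-{[(2E)-3-methylpent-2-en-4-yn-1-yl]oxy}-2H-chromen-2-one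
Conditions: PPh3, DIAD, THF, 0 °C to rt
Reagents that add atoms: none
Why: Mitsunobu etherification of an acidic phenol with a primary allylic alcohol proceeds by SN2 at CH2, so the (E) alkene is untouched.

Step 5
Reactants: 8 7-{[(2E)-3-methylpent-2-en-4-yn-1-yl]oxy}-2H-chromen-2-one
Product: 9 7-{[(2E)-3-methylpenta-2,4-dien-1-yl]oxy}-2H-chromen-2-one
Conditions: H2 (1 atm), Pd/CaCO3 poisoned with Pb(OAc)2, quinoline, EtOAc, rt, stopped after 1 equiv H2
Reagents that add atoms: none
Why: Lindlar semihydrogenation stops a terminal alkyne at the vinyl stage and leaves the trisubstituted (E) alkene, the coumarin C3=C4 bond and the allylic aryl ether intact, giving the (E)-diene.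

Step 6
Reactants: 5 4,4,6-trimethyl-3-(phenylsulfanyl)cyclohexa-2,5-dien-1-one; 9 7-{[(2E)-3-methylpenta-2,4-dien-1-yl]oxy}-2H-chromen-2-one
Product: 10 7-{[(1R,4aS,8aS)-2,5,5,8a-tetramethyl-8-oxo-6-(phenylsulfanyl)-1,4,4a,5,8,8a-hexahydronaphthalen-1-yl]methoxy}-2H-chromen-2-one
Conditions: (S)-1-(2-methylphenyl)-3,3-diphenyltetrahydro-1H,3H-pyrrolo[1,2-c][1,3,2]oxazaborole (20 mol%) + Tf2NH (18 mol%), CH2Cl2, −40 to 0 °C, 9 (1.5 equiv) added slowly to the preformed catalyst–5 complex
Reagents that add atoms: none
Why: Proposed new method: the chiral oxazaborolidinium ion should bind the carbonyl oxygen of 5 (the strongest Lewis base present) on the lone pair next to C2–H, its aryl group covering one face of the flat dienone, and a concerted, asynchronous [4+2] cycloaddition follows in which the unsubstituted diene terminus bonds first to the β-carbon C5 and the CH2OAr-bearing terminus then closes onto the methyl-bearing α-carbon (C6 of 5, C10 of the target) to make the quaternary centre. The closest known reactions are the oxazaborolidinium-catalysed enantioselective Diels–Alder reactions of quinone monoketals, methyl-substituted benzoquinones and cyclohexenones, and the Lewis-acid Diels–Alder reactions of 2-methylcyclohexenones such as carvone with 1-substituted dienes; new is the dienophile class, a 3-thio-substituted 4,4-dialkyl-2,5-cyclohexadienone reacting at its α-methyl double bond. Ring B is closed by intermolecular [4+2] cycloaddition, suprafacial on both partners. The cis ring fusion (H-5/CH3-10) follows from the ring (Z) geometry of the dienophile; C9 follows from the (E) diene and the endo transition state with ring A under the diene (the exo mode presses the diene methyl against the angular methyl), which puts CH2OAr trans to CH3-10; the absolute sense comes from the catalyst, which must leave open the face that is Re at the methyl-bearing carbon and Si at C5 of 5 (the (S) catalyst is proposed, its antipode is taken if the sense is found opposite). Site selectivity is secured by the sulfur donor, which deactivates and encumbers C2=C3; regioselectivity by the 1-substituent rule of the diene and by the fact that only its CH2 terminus can reach the neopentyl β-carbon; the acid-labile dienyl aryl ether is spared by low temperature and slow addition.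

Step 7
Reactants: 10 Diels–Alder adduct (name as in step 6)
Product: 12 7-{[(1R,4aS,8aS)-2,5,5,8a-tetramethyl-6-oxo-1,4,4a,5,6,8a-hexahydronaphthalen-1-yl]methoxy}-2H-chromen-2-one, via allylic alcohol 11 (not isolated)
Conditions: NaBH4, CeCl3·7H2O, MeOH–THF, −20 °C; then 2 M aq HCl, THF, rt
Reagents that add atoms: water, O
Why: Luche reduction is selective for the ketone over the coumarin lactone, and acid then ionises the allylic alcohol to a sulfur-stabilised allyl cation that takes up water at C3 and loses thiophenol (sulfur variant of the Stork–Danheiser 1,3-carbonyl transposition), so the activating C1 oxygen is removed and the C3 ketone appears as the Δ1-enone with no enolisable stereocentre at risk.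

Step 8
Reactants: 12 enone (name as in step 7)
Product: 14 7-{[(1R,4aS,8aS)-2,5,5,8a-tetramethyl-6-oxo-1,4,4a,5,6,7,8,8a-octahydronaphthalen-1-yl]methoxy}-2H-chromen-2-one (target), via silyl enol ether 13 (not isolated)
Conditions: [(Ph3P)CuH]6 (5 mol%), PhMe2SiH (1.5 equiv), toluene, rt; then 1 M aq HCl, THF, 0 °C
Reagents that add atoms: none
Why: Copper hydride conjugate reduction (catalytic [(Ph3P)CuH]6 with a silane) is selective for the enone over the less electrophilic coumarin and the isolated trisubstituted alkene, and hydrolysis of the silyl enol ether gives the saturated C3 ketone; no stereocentre is formed or touched.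

**Compound list**

1 | 2,4,4-trimethylcyclohex-2-en-1-one | CC1=CC(C)(C)CCC1=O | starting material
2 | 2,4,4-trimethylcyclohexa-2,5-dien-1-one | CC1=CC(C)(C)C=CC1=O | intermediate
3 | rac-2,4,4-trimethyl-5-(phenylsulfanyl)cyclohex-2-en-1-one | CC1=CC(C)(C)C(Sc2ccccc2)CC1=O | intermediate
4 | 5-chloro-2,4,4-trimethyl-5-(phenylsulfanyl)cyclohex-2-en-1-one (racemic, not isolated) | CC1=CC(C)(C)C(Cl)(Sc2ccccc2)CC1=O | intermediate
5 | 4,4,6-trimethyl-3-(phenylsulfanyl)cyclohexa-2,5-dien-1-one | CC1=CC(C)(C)C(Sc2ccccc2)=CC1=O | intermediate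
6 | umbelliferone (7-hydroxy-2H-chromen-2-one) | O=c1ccc2ccc(O)cc2o1 | starting material
7 | (2E)-3-methylpent-2-en-4-yn-1-ol | C#C/C(C)=C/CO | starting material
8 | 7-{[(2E)-3-methylpent-2-en-4-yn-1-yl]oxy}-2H-chromen-2-one | C#C/C(C)=C/COc1ccc2ccc(=O)oc2c1 | intermediate
9 | 7-{[(2E)-3-methylpenta-2,4-dien-1-yl]oxy}-2H-chromen-2-one | C=C/C(C)=C/COc1ccc2ccc(=O)oc2c1 | intermediate
10 | 7-{[(1R,4aS,8aS)-2,5,5,8a-tetramethyl-8-oxo-6-(phenylsulfanyl)-1,4,4a,5,8,8a-hexahydronaphthalen-1-yl]methoxy}-2H-chromen-2-one (cis-fused; H-4a, CH3-8a and H-1 on one face) | CC1=CC[C@@H]2C(C)(C)C(Sc3ccccc3)=CC(=O)[C@]2(C)[C@@H]1COc1ccc2ccc(=O)oc2c1 | intermediate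
11 | 7-{[(1R,4aS,8aS)-8-hydroxy-2,5,5,8a-tetramethyl-6-(phenylsulfanyl)-1,4,4a,5,8,8a-hexahydronaphthalen-1-yl]methoxy}-2H-chromen-2-one (C8 epimers, not isolated) | CC1=CC[C@@H]2C(C)(C)C(Sc3ccccc3)=CC(O)[C@]2(C)[C@@H]1COc1ccc2ccc(=O)oc2c1 | intermediate
12 | 7-{[(1R,4aS,8aS)-2,5,5,8a-tetramethyl-6-oxo-1,4,4a,5,6,8a-hexahydronaphthalen-1-yl]methoxy}-2H-chromen-2-one | CC1=CC[C@@H]2C(C)(C)C(=O)C=C[C@]2(C)[C@@H]1COc1ccc2ccc(=O)oc2c1 | intermediate
13 | 7-{[(1R,4aS,8aS)-6-{[dimethyl(phenyl)silyl]oxy}-2,5,5,8a-tetramethyl-1,4,4a,5,8,8a-hexahydronaphthalen-1-yl]methoxy}-2H-chromen-2-one (not isolated) | CC1=CC[C@@H]2C(C)(C)C(O[Si](C)(C)c3ccccc3)=CC[C@]2(C)[C@@H]1COc1ccc2ccc(=O)oc2c1 | intermediate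
14 | 7-{[(1R,4aS,8aS)-2,5,5,8a-tetramethyl-6-oxo-1,4,4a,5,6,7,8,8a-octahydronaphthalen-1-yl]methoxy}-2H-chromen-2-one | CC1=CC[C@@H]2C(C)(C)C(=O)CC[C@]2(C)[C@@H]1COc1ccc2ccc(=O)oc2c1 | target

**Totals**

Total step count: 8.
Longest linear sequence: 6 steps (steps 1, 2, 3, 6, 7, 8; 1 → 2 → 3 → 5 → 10 → 12 → 14).

**Steps most likely to fail**

Step 6 (labelled step). What may go wrong: no turnover, because the dienophile is hindered at both alkene carbons and its carbonyl is deactivated by the sulfur donor; acid-induced ionisation of the dienyl aryl ether; insufficient face or regio selection. The fallback uses known chemistry, sets out from 5 and 7 and comes back at 10. The union is run in racemic form with a stoichiometric achiral Lewis acid and an acid-stable diene, and the absolute configuration comes from an enzymatic resolution. Alcohol 7 is acetylated (Ac2O, pyridine) to (2E)-3-methylpent-2-en-4-yn-1-yl acetate F1, which is semihydrogenated as in step 5 to (2E)-3-methylpenta-2,4-dien-1-yl acetate F2. Diene F2 and 5 are combined with EtAlCl2 (CH2Cl2–toluene, −40 °C to rt) to give the racemic endo adduct, rac-[(1R*,4aS*,8aS*)-2,5,5,8a-tetramethyl-8-oxo-6-(phenylsulfanyl)-1,4,4a,5,8,8a-hexahydronaphthalen-1-yl]methyl acetate F3. Lipase-catalysed hydrolysis (Burkholderia cepacia lipase, pH 7 buffer–acetone, run to about half conversion) serves as kinetic resolution and gives (4aS,8R,8aS)-8-(hydroxymethyl)-4,4,7,8a-tetramethyl-3-(phenylsulfanyl)-4a,5,8,8a-tetrahydronaphthalen-1(4H)-one F4. It is taken from the hydrolysed fraction, or from the recovered acetate after K2CO3/MeOH if the enzyme prefers the antipode. Mitsunobu coupling of F4 with 6 (PPh3, DIAD, THF) gives 10.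

Step 7. What may go wrong: hydride attack on the coumarin lactone while the hindered C1 ketone reduces slowly; re-addition of the liberated thiophenol to the coumarin or to the enone; acid-induced migration of the C7=C8 double bond. The fallback sets out from 5 and 7 and comes back at 12: the coumarin is attached only after the transposition. Alcohol 7 is silylated (TBSCl, imidazole, DMF) to tert-butyl(dimethyl){[(2E)-3-methylpent-2-en-4-yn-1-yl]oxy}silane F5 and semihydrogenated as in step 5 to tert-butyl(dimethyl){[(2E)-3-methylpenta-2,4-dien-1-yl]oxy}silane F6. Cycloaddition of F6 with 5 under the conditions of step 6 gives (4aS,8R,8aS)-8-({[tert-butyl(dimethyl)silyl]oxy}methyl)-4,4,7,8a-tetramethyl-3-(phenylsulfanyl)-4a,5,8,8a-tetrahydronaphthalen-1(4H)-one F7. LiAlH4 (Et2O, 0 °C) gives the allylic alcohol F8 (not isolated). Aqueous HCl in THF then effects the transposition and cleaves the silyl ether, giving (4aS,5R,8aS)-5-(hydroxymethyl)-1,1,4a,6-tetramethyl-4a,5,8,8a-tetrahydronaphthalen-2(1H)-one F9. Mitsunobu coupling of F9 with 6 gives 12.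

Step 8. What may go wrong: over-reduction of the coumarin C3=C4 bond, or incomplete conversion of the enone, whose β-carbon is flanked by the quaternary centre. The fallback sets out from 12 and comes back at 14: the formal 1,4-reduction is done in two steps by hetero-Michael addition and radical reduction. Benzeneselenol (PhSeH, cat. Et3N, CH2Cl2) adds to the enone to give 7-{[(1R,4aR,8aS)-2,5,5,8a-tetramethyl-6-oxo-8-(phenylselanyl)-1,4,4a,5,6,7,8,8a-octahydronaphthalen-1-yl]methoxy}-2H-chromen-2-one F10. Bu3SnH with AIBN (toluene, 80 °C) removes the selenium and gives 14.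

**Further compounds**

F1 | step 6 | (2E)-3-methylpent-2-en-4-yn-1-yl acetate | C#C/C(C)=C/COC(C)=O
F2 | step 6 | (2E)-3-methylpenta-2,4-dien-1-yl acetate | C=C/C(C)=C/COC(C)=O
F3 | step 6 | rac-[(1R*,4aS*,8aS*)-2,5,5,8a-tetramethyl-8-oxo-6-(phenylsulfanyl)-1,4,4a,5,8,8a-hexahydronaphthalen-1-yl]methyl acetate | CC1=CC[C@@H]2C(C)(C)C(Sc3ccccc3)=CC(=O)[C@]2(C)[C@@H]1COC(C)=O
F4 | step 6 | (4aS,8R,8aS)-8-(hydroxymethyl)-4,4,7,8a-tetramethyl-3-(phenylsulfanyl)-4a,5,8,8a-tetrahydronaphthalen-1(4H)-one | CC1=CC[C@@H]2C(C)(C)C(Sc3ccccc3)=CC(=O)[C@]2(C)[C@@H]1CO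
F5 | step 7 | tert-butyl(dimethyl){[(2E)-3-methylpent-2-en-4-yn-1-yl]oxy}silane | C#C/C(C)=C/CO[Si](C)(C)C(C)(C)C
F6 | step 7 | tert-butyl(dimethyl){[(2E)-3-methylpenta-2,4-dien-1-yl]oxy}silane | C=C/C(C)=C/CO[Si](C)(C)C(C)(C)C
F7 | step 7 | (4aS,8R,8aS)-8-({[tert-butyl(dimethyl)silyl]oxy}methyl)-4,4,7,8a-tetramethyl-3-(phenylsulfanyl)-4a,5,8,8a-tetrahydronaphthalen-1(4H)-one | CC1=CC[C@@H]2C(C)(C)C(Sc3ccccc3)=CC(=O)[C@]2(C)[C@@H]1CO[Si](C)(C)C(C)(C)C
F8 | step 7 | (4aS,8R,8aS)-8-({[tert-butyl(dimethyl)silyl]oxy}methyl)-4,4,7,8a-tetramethyl-3-(phenylsulfanyl)-1,4,4a,5,8,8a-hexahydronaphthalen-1-ol (C1 epimers, not isolated) | CC1=CC[C@@H]2C(C)(C)C(Sc3ccccc3)=CC(O)[C@]2(C)[C@@H]1CO[Si](C)(C)C(C)(C)C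
F9 | step 7 | (4aS,5R,8aS)-5-(hydroxymethyl)-1,1,4a,6-tetramethyl-4a,5,8,8a-tetrahydronaphthalen-2(1H)-one | CC1=CC[C@@H]2C(C)(C)C(=O)C=C[C@]2(C)[C@@H]1CO
F10 | step 8 | 7-{[(1R,4aR,8aS)-2,5,5,8a-tetramethyl-6-oxo-8-(phenylselanyl)-1,4,4a,5,6,7,8,8a-octahydronaphthalen-1-yl]methoxy}-2H-chromen-2-one (C8 epimers) | CC1=CC[C@@H]2C(C)(C)C(=O)CC([Se]c3ccccc3)[C@]2(C)[C@@H]1COc1ccc2ccc(=O)oc2c1
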